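## Retrosynthetic overview

1. The target comes from a 1‑methoxy‑4‑(PMB‑oxy)pyridinium salt, which comes from the pyridine N‑oxide, which comes from the (5S,8R)‑tetrahydroquinoline. N–OMe is made by N‑oxidation and O‑methylation while O4 is masked; loss of PMB then reveals the 4‑pyridone.
2. Key step: both stereocentres are traced back to a flat, achiral 5,8‑disubstituted quinoline. In the forward direction, one carbocycle‑selective, enantioselective cis‑hydrogenation sets C5 and C8 together.
3. The quinoline comes from a Conrad–Limpach annulation of 2‑methoxy‑5‑(5‑phenylpentyl)aniline with methyl 2‑methoxyacetoacetate. This delivers 2‑Me, 3‑OMe and 4‑O.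
4. The aniline comes from a B‑alkyl Suzuki coupling of 5‑bromo‑2‑methoxyaniline with 5‑phenylpent‑1‑ene. The ketoester comes from a crossed Claisen reaction.
5. Ring order: the benzene ring is bought, the pyridine ring is annulated onto it, and the benzene ring is then dearomatised into the chiral cyclohexane. This avoids the usual plan of building a pyridone on a chiral cyclohexanone and reducing a C8 ketone.

**Assumptions**
- With quinoline numbering, the target SMILES decodes as the cis‑(5S,8R) isomer (C5 = S, C8 = R, chain and 8‑OMe on the same face).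
- The sense of induction of PhTRAP on this substrate cannot be predicted. The ligand antipode that gives (5S,8R) is used; both antipodes are accessible.
- Ketoester 3 is made rather than assumed to be purchasable.

## Route

**Step 1**
- Reactants: 1 methyl methoxyacetate; 2 N‑methoxy‑N‑methylacetamide
- Product: 3 methyl 2‑methoxy‑3‑oxobutanoate (racemic, enolisable)
- Conditions: LDA (1.1 equiv), THF, −78 °C; then 2, −78 → 0 °C; aq NH4Cl
- Reagents that add atoms: none (all atoms come from 1 and 2)
- Why: This is a crossed Claisen‑type acylation in which the chelated ester enolate adds to the Weinreb amide to give a stable tetrahedral chelate that collapses only on quench, which suppresses self‑condensation, O‑acylation and proton transfer; the α‑carbon becomes sp2 later, so no stereocentre matters.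

**Step 2**
- Reactants: 4 5‑phenylpent‑1‑ene; 5 5‑bromo‑2‑methoxyaniline
- Product: 6 2‑methoxy‑5‑(5‑phenylpentyl)aniline
- Conditions: 4, 9‑BBN, THF, 0 °C → rt; then 5, Pd(dppf)Cl2 (3 mol %), aq K3PO4, THF/DMF, 65 °C
- Reagents that add atoms: none (9‑BBN is lost)
- Why: This is an anti‑Markovnikov hydroboration followed by a B‑alkyl Suzuki–Miyaura coupling, in which the primary alkyl‑9‑BBN transfers cleanly with dppf and the free NH2 and OMe are tolerated.

**Step 3**
- Reactants: 6; 3
- Product: 7 methyl (E)‑2‑methoxy‑3‑{[2‑methoxy‑5‑(5‑phenylpentyl)phenyl]amino}but‑2‑enoate (NH cis to the ester, hydrogen‑bonded)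
- Conditions: p‑TsOH·H2O (2 mol %), cyclohexane, Dean–Stark, reflux
- Reagents that add atoms: none
- Why: This is the ketone–aniline condensation that forms the first stage of the Conrad–Limpach sequence; at about 80 °C or below the enaminoester forms in preference to the Knorr anilide, and the α‑OMe makes the ketone more electrophilic.

**Step 4**
- Reactants: 7
- Product: 8 3,8‑dimethoxy‑2‑methyl‑5‑(5‑phenylpentyl)quinolin‑4(1H)‑one
- Conditions: Ph2O, 250 °C, 20 min (−MeOH)
- Reagents that add atoms: none
- Why: This is the Conrad–Limpach thermal cyclisation, in which loss of MeOH gives an imidoylketene that undergoes 6π closure onto the only free ortho carbon, so the placement of the chain at C5 and OMe at C8 is unambiguous.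

**Step 5**
- Reactants: 8
- Product: 9 3,8‑dimethoxy‑4‑[(4‑methoxybenzyl)oxy]‑2‑methyl‑5‑(5‑phenylpentyl)quinoline
- Conditions: PMBCl, Ag2CO3, toluene, 80 °C, dark
- Reagents that add atoms: 4‑methoxybenzyl chloride, COc1ccc(CCl)cc1
- Why: This is a silver‑salt O‑alkylation of the ambident quinolone, O‑selective because N1 is flanked by 2‑Me and 8‑OMe; it gives a true quinoline for step 6 and masks O4 with an acid‑labile group.

**Step 6 (key step)**
- Reactants: 9
- Product: 10 (5S,8R)‑3,8‑dimethoxy‑4‑[(4‑methoxybenzyl)oxy]‑2‑methyl‑5‑(5‑phenylpentyl)‑5,6,7,8‑tetrahydroquinoline (5,8‑cis)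
- Conditions: [Ru(η3‑methallyl)2(cod)] (5 mol %), (S,S)‑(R,R)‑PhTRAP (5.5 mol %), H2 (8 MPa), i‑PrOH, 80 °C, 48 h
- Reagents that add atoms: none (H2 only)
- Why: Proposed new method: Ru–H complexes of the trans‑chelating PhTRAP ligand are known to hydrogenate the carbocycle rather than the pyridine ring of quinolines (enantioselectively for 8‑substituted cases) and to reduce alkoxynaphthalene rings without C–O cleavage while leaving isolated benzene rings intact, and Ru–NHC catalysts behave the same way on 2,3‑disubstituted quinoxalines; here the pentasubstituted pyridine ring is sterically blocked, the fused benzo ring is the only arene with lowered resonance energy (so Ph and PMB survive), both H2 molecules are delivered to the Ru‑bound face to give the cis‑5,8 relationship, and the chiral pocket selects the face to give (5S,8R); the extension beyond known scope is the 5,8‑disubstitution.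

**Step 7**
- Reactants: 10
- Product: 11 (5S,8R)‑3,8‑dimethoxy‑4‑[(4‑methoxybenzyl)oxy]‑2‑methyl‑5‑(5‑phenylpentyl)‑5,6,7,8‑tetrahydroquinoline 1‑oxide
- Conditions: mCPBA (1.3 equiv), CH2Cl2, 0 °C → rt; aq Na2CO3 wash (recrystallise to raise er)
- Reagents that add atoms: mCPBA, O=C(OO)c1cccc(Cl)c1 (delivers O)
- Why: This is a peracid pyridine N‑oxidation in which the electron‑rich 4‑alkoxypyridine nitrogen is the only oxidisable site, so the ethers, arenes and both stereocentres are untouched.

**Step 8**
- Reactants: 11
- Product: 12 (5S,8R)‑1,3,8‑trimethoxy‑4‑[(4‑methoxybenzyl)oxy]‑2‑methyl‑5‑(5‑phenylpentyl)‑5,6,7,8‑tetrahydroquinolin‑1‑ium triflate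
- Conditions: MeOTf (1.1 equiv), 2,6‑di‑tert‑butyl‑4‑methylpyridine (0.2 equiv), CH2Cl2, −20 → 0 °C
- Reagents that add atoms: methyl triflate, COS(=O)(=O)C(F)(F)F (CH3 and the triflate counter‑ion)
- Why: This is O‑alkylation of an N‑oxide to form an N‑alkoxypyridinium salt; because O4 is still blocked the methyl group can only end up on N–O, and the essentially non‑basic medium prevents anhydrobase formation at C8–H or 2‑CH3, so C8 is not epimerised.

**Step 9**
- Reactants: 12
- Product: 13 Waltherione H, (5S,8R)‑1,3,8‑trimethoxy‑2‑methyl‑5‑(5‑phenylpentyl)‑5,6,7,8‑tetrahydroquinolin‑4(1H)‑one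
- Conditions: TFA/CH2Cl2 (1:4), anisole (5 equiv), 0 °C → rt; then aq NaHCO3
- Reagents that add atoms: none
- Why: This is an acidolytic (SN1) PMB cleavage in which the pyridinium makes O4 an excellent leaving group, the PMB cation is trapped by anisole (Friedel–Crafts), and the methyl ethers and N–OMe are inert to TFA; bicarbonate removes only the acidic 4‑OH proton, so neither stereocentre is affected.

## Compound list

| No. | Name | SMILES | Role |
|---|---|---|---|
| 1 | methyl methoxyacetate | COCC(=O)OC | starting material |
| 2 | N‑methoxy‑N‑methylacetamide | CC(=O)N(C)OC | starting material |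
| 3 | methyl 2‑methoxy‑3‑oxobutanoate | COC(=O)C(OC)C(C)=O | intermediate |
| 4 | 5‑phenylpent‑1‑ene | C=CCCCc1ccccc1 | starting material |
| 5 | 5‑bromo‑2‑methoxyaniline | COc1ccc(Br)cc1N | starting material |
| 6 | 2‑methoxy‑5‑(5‑phenylpentyl)aniline | COc1ccc(CCCCCc2ccccc2)cc1N | intermediate |
| 7 | methyl (E)‑2‑methoxy‑3‑(arylamino)but‑2‑enoate | COC(=O)/C(OC)=C(\Nc1cc(CCCCCc2ccccc2)ccc1OC)C | intermediate |
| 8 | 3,8‑dimethoxy‑2‑methyl‑5‑(5‑phenylpentyl)quinolin‑4(1H)‑one | COc1c(C)[nH]c2c(OC)ccc(CCCCCc3ccccc3)c2c1=O | intermediate |
| 9 | 4‑PMBO‑3,8‑dimethoxy‑2‑methyl‑5‑(5‑phenylpentyl)quinoline | COc1c(C)nc2c(OC)ccc(CCCCCc3ccccc3)c2c1OCc4ccc(OC)cc4 | intermediate |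
| 10 | (5S,8R)‑tetrahydroquinoline | COc1c(C)nc2c(c1OCc3ccc(OC)cc3)[C@@H](CCCCCc3ccccc3)CC[C@H]2OC | intermediate |
| 11 | (5S,8R)‑N‑oxide | COc1c(C)[n+]([O-])c2c(c1OCc3ccc(OC)cc3)[C@@H](CCCCCc3ccccc3)CC[C@H]2OC | intermediate |
| 12 | (5S,8R)‑N‑methoxypyridinium triflate | COc1c(C)[n+](OC)c2c(c1OCc3ccc(OC)cc3)[C@@H](CCCCCc3ccccc3)CC[C@H]2OC.[O-]S(=O)(=O)C(F)(F)F | intermediate |
| 13 | Waltherione H | COc1c(C)n(OC)c2c(c1=O)[C@@H](CCCCCc1ccccc1)CC[C@H]2OC | target |

## Step count

- Total steps: 9
- Longest linear sequence: 8 (steps 2, or 1, then 3 → 9)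

## Steps most likely to fail

1. **Step 6.** The risks are no turnover on the hindered 5,8‑disubstituted ring, modest er or dr, and loss of the C8–OMe.
   - Fallback: set the two centres separately.
   - A Cu/phosphoramidite asymmetric conjugate addition of the alkylzirconocene from 4 (Schwartz reagent) to cyclohex‑2‑enone fixes C5.
   - C‑acylation of the enolate and closure with ammonia then builds the pyridone on the chiral ring.
   - C8–O is introduced by N‑oxide formation, Boekelheide rearrangement to the acetate, oxidation to the 8‑ketone, Noyori transfer hydrogenation (catalyst‑controlled cis) and methylation with MeI. The end‑game is unchanged.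
2. **Step 4.** The risk is failure of the 250 °C closure onto the ortho carbon next to the chain, or decomposition of the α‑methoxy enaminoester.
   - Fallback: form the C4–C4a bond first by Sugasawa ortho‑acylation of 6 (BCl3/AlCl3, methoxyacetonitrile).
   - N‑acetylation and a base‑mediated Camps cyclisation (t‑BuOK, below 100 °C) then give 8.
3. **Step 8 (with step 9).** The risks are premature or intermolecular PMB transfer and side reactions at the lateral positions of the N‑methoxypyridinium salt.
   - Fallback: reverse the order. Cleave PMB from N‑oxide 11 with TFA to give the 1‑hydroxy‑4‑pyridone.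
   - Alkylate its N–O⁻ with MeI/K2CO3 or TMSCHN2 and remove any 4‑methoxy N‑oxide isomer by chromatography.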